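**Retrosynthetic overview**
1. Target 28 ⇐ 20-fold O-demethylation of 27 ⇐ sixfold Dakin oxidation of hexa-aldehyde 25; every CHO is a latent OH that first serves as an SNAr activator.
2. 25 ⇐ four iterative SNAr ether unions of a fluoro-aldehyde chain end (18 → 20 → 22 → 24) with the phenol of two-ring unit 13 (three times) and of its capped form 15. The unit's own fluoride is switched off as a dimethyl acetal and armed by the acid work-up.
3. Unit 13 ⇐ key C–C bond: 1-methoxyvinyllithium (an acetyl anion equivalent) adds to a carbonyl of aryl methyl squarate 7, joining two oxygen-bearing, normally electrophilic carbons. O-methylation and thermal 4π-opening/6π-closure then grow the pentaoxygenated ring directly on the ether oxygen.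
4. 7 ⇐ phenol 4 + squaryl dichloride + MeOH; 4 ⇐ 2-fluoro-3-methoxybenzaldehyde by acetalisation and Ir-catalysed C–H borylation/oxidation.
5. Ring order: the pentaoxygenated ring (rings 3, 5, 7, 9) is the only ring constructed, once, in 13; the other six rings are bought as arenes; the chain is assembled from ring 1 toward ring 10.

Assumption: the target has no stereocentre and no stable stereoaxis, so the achiral compound itself is the single species required.

Ring key: ring 1 = terminal 2,4,6-trihydroxyphenyl; rings 2, 4, 6, 8 = 2,6-dihydroxy-1,4-phenylene; rings 3, 5, 7, 9 = 3,4,5-trihydroxy-1,2-phenylene (O at C1 to the preceding ring, O at C2 to the following ring); ring 10 = terminal 3,4,5-trihydroxyphenyl.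

**Route**

Step 1
Reactants: 1 2-fluoro-3-methoxybenzaldehyde
Product: 2 1-(dimethoxymethyl)-2-fluoro-3-methoxybenzene
Conditions: HC(OMe)3 (3 equiv), p-TsOH·H2O (2 mol%), MeOH, rt; Et3N quench
Reagents that add atoms: trimethyl orthoformate, COC(OC)OC; methanol, CO
Why: Acid-catalysed acetalisation (orthoformate as water scavenger) masks the aldehyde against organolithiums and switches off its SNAr activation; no stereocentre is formed.

Step 2
Reactants: 2 1-(dimethoxymethyl)-2-fluoro-3-methoxybenzene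
Product: 4 3-(dimethoxymethyl)-4-fluoro-5-methoxyphenol, via arylboronate 3 (not isolated)
Conditions: [Ir(OMe)(cod)]2 (1.5 mol%), 4,4'-di-tert-butyl-2,2'-bipyridine (3 mol%), B2pin2 (1.0 equiv), THF, 80 °C; then 30% H2O2, aq NaOH, 0 °C to rt; NH4Cl work-up
Reagents that add atoms: bis(pinacolato)diboron, CC1(C)OB(OC1(C)C)B1OC(C)(C)C(C)(C)O1 (boron stays only in 3); hydrogen peroxide, OO
Why: Sterically controlled Ir-catalysed C–H borylation takes the only C–H without an ortho substituent (C5), and basic peroxide oxidation of the C–B bond gives the phenol while the acetal survives (Hartwig–Miyaura borylation/oxidation).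

Step 3
Reactants: 4 3-(dimethoxymethyl)-4-fluoro-5-methoxyphenol; 5 3,4-dichlorocyclobut-3-ene-1,2-dione (squaryl dichloride)
Product: 7 3-[3-(dimethoxymethyl)-4-fluoro-5-methoxyphenoxy]-4-methoxycyclobut-3-ene-1,2-dione, via aryl chlorosquarate 6 (not isolated)
Conditions: 5 (1.05 equiv), i-Pr2NEt (1.0 equiv), CH2Cl2, −78 °C; then MeOH (1.5 equiv), i-Pr2NEt (1.1 equiv), −78 to 0 °C
Reagents that add atoms: methanol, CO
Why: Two successive addition–elimination (vinylogous acyl substitution) events on squaryl dichloride, first by the phenoxide and then by methanol, give the mixed aryl methyl squarate; the amine buffer protects the acetal.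

Step 4
Reactants: 7 3-[3-(dimethoxymethyl)-4-fluoro-5-methoxyphenoxy]-4-methoxycyclobut-3-ene-1,2-dione; 8 methyl vinyl ether
Product: 13 2-[3-(dimethoxymethyl)-4-fluoro-5-methoxyphenoxy]-3,4,5-trimethoxyphenol, via lithium alkoxide 9 (not isolated), via cyclobutenone methyl ether 10 (not isolated), via Z-dienylketene 11 (not isolated), via cyclohexadienone 12 (not isolated)
Conditions: 8 (1.6 equiv), t-BuLi (1.3 equiv), THF, −78 to 0 °C, recool to −78 °C; add 7, −78 °C, 30 min; MeOTf (2 equiv), −78 to −20 °C; NaHCO3 work-up (no acid); then toluene, 110 °C, 2 h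
Reagents that add atoms: methyl triflate, COS(=O)(=O)C(F)(F)F; tert-butyllithium, [Li]C(C)(C)C (lithium only, in 9)
Why: Proposed new method: 1-methoxyvinyllithium (acetyl anion equivalent) should add 1,2 to the carbonyl of 7 that is flanked by the small C–OMe carbon and conjugated only to the weaker aryloxy donor (the other carbonyl is the more deactivated vinylogous methyl ester), O-methylation caps that oxygen, and heating then causes conrotatory 4π ring opening (OMe outward) to the Z-dienylketene, 6π closure and tautomerisation, so that the only free phenol is the one next to the aryl ether; the closest known reaction is the Moore–Liebeskind ring expansion of 4-alkenyl-4-hydroxycyclobutenones made from dialkyl squarates, and the stereocentre of racemic 9/10 is destroyed on ring opening.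

Step 5
Reactants: 13 2-[3-(dimethoxymethyl)-4-fluoro-5-methoxyphenoxy]-3,4,5-trimethoxyphenol
Product: 15 5-(2-hydroxy-4,5,6-trimethoxyphenoxy)-2,3-dimethoxybenzaldehyde, via fluoro aldehyde 14 (not isolated)
Conditions: 1 M HCl, THF, rt; then slow addition to NaOMe (10 equiv), MeOH (0.02 M), 65 °C; NH4Cl work-up
Reagents that add atoms: water, O; sodium methoxide, [Na+].[O-]C
Why: Acetal hydrolysis unmasks the ortho-formyl group, which activates the fluoride for SNAr by methoxide; the large excess of methoxide and high dilution outcompete self-condensation through the phenoxide.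

Step 6
Reactants: 4 3-(dimethoxymethyl)-4-fluoro-5-methoxyphenol; 16 4-bromo-3,5-dimethoxybenzaldehyde
Product: 18 2-fluoro-5-(4-formyl-2,6-dimethoxyphenoxy)-3-methoxybenzaldehyde, via two-ring acetal 17 (not isolated)
Conditions: CuI (10 mol%), picolinic acid (20 mol%), K3PO4 (2 equiv), DMSO, 90 °C; then 1 M HCl, THF, rt
Reagents that add atoms: water, O
Why: Ullmann-type Cu-catalysed C–O coupling of an unhindered phenol with a para-formyl-activated aryl bromide makes the ring 1–ring 2 ether, and the acid work-up arms the fluoride of ring 2 by releasing its ortho aldehyde.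

Step 7
Reactants: 18 2-fluoro-5-(4-formyl-2,6-dimethoxyphenoxy)-3-methoxybenzaldehyde; 13 2-[3-(dimethoxymethyl)-4-fluoro-5-methoxyphenoxy]-3,4,5-trimethoxyphenol
Product: 20 four-ring fluoro trialdehyde (rings 1-4), via four-ring acetal 19 (not isolated)
Conditions: 13 (1.2 equiv), Cs2CO3 (2 equiv), DMSO (degassed), 90–100 °C; then 1 M HCl, THF, rt
Reagents that add atoms: water, O
Why: SNAr: the ortho-formyl group activates the fluoride of 18 toward the phenoxide of 13, whose own fluoride is inert while its aldehyde is an acetal, and fluoride leaves far faster than any aryloxide so the existing ethers are not exchanged; the acid work-up then arms the new chain end.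

Step 8
Reactants: 20 four-ring fluoro trialdehyde; 13 2-[3-(dimethoxymethyl)-4-fluoro-5-methoxyphenoxy]-3,4,5-trimethoxyphenol
Product: 22 six-ring fluoro tetra-aldehyde (rings 1-6), via six-ring acetal 21 (not isolated)
Conditions: 13 (1.2 equiv), Cs2CO3 (2 equiv), DMSO, 90–100 °C; then 1 M HCl, THF, rt
Reagents that add atoms: water, O
Why: The same SNAr/unmasking cycle as in step 7 adds rings 5 and 6; the reacting site is electronically identical to that of 18.

Step 9
Reactants: 22 six-ring fluoro tetra-aldehyde; 13 2-[3-(dimethoxymethyl)-4-fluoro-5-methoxyphenoxy]-3,4,5-trimethoxyphenol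
Product: 24 eight-ring fluoro penta-aldehyde (rings 1-8), via eight-ring acetal 23 (not isolated)
Conditions: 13 (1.3 equiv), Cs2CO3 (2 equiv), DMSO, 90–100 °C; then 1 M HCl, THF, rt
Reagents that add atoms: water, O
Why: Third SNAr/unmasking cycle, adding rings 7 and 8.

Step 10
Reactants: 24 eight-ring fluoro penta-aldehyde; 15 5-(2-hydroxy-4,5,6-trimethoxyphenoxy)-2,3-dimethoxybenzaldehyde
Product: 25 ten-ring hexa-aldehyde (rings 1-10)
Conditions: 15 (1.3 equiv), Cs2CO3 (2 equiv), DMSO, 100 °C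
Reagents that add atoms: none
Why: Final SNAr with the capped unit, which has no leaving group of its own (OMe ortho to CHO is not displaced), completes the nona-ether backbone.

Step 11
Reactants: 25 ten-ring hexa-aldehyde
Product: 27 ten-ring hexaphenol, via hexaformate 26 (not isolated)
Conditions: mCPBA (9 equiv), NaHCO3, CH2Cl2, 0 °C to rt; Na2S2O3 quench; then K2CO3, MeOH, rt, Ar
Reagents that add atoms: mCPBA, OOC(=O)c1cccc(Cl)c1
Why: Dakin oxidation through Baeyer–Villiger aryl migration: each aldehyde sits on a ring with an ortho or para oxygen donor, so aryl migrates to give the formate, and the phenols are released by methanolysis only after the oxidant is destroyed.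

Step 12
Reactants: 27 ten-ring hexaphenol
Product: 28 CNP0255890.0
Conditions: BBr3 (60 equiv), CH2Cl2, −78 °C to rt, 24 h, Ar; MeOH/H2O quench at 0 °C; evaporation; reversed-phase chromatography with degassed H2O/MeCN (0.1% HCO2H)
Reagents that add atoms: none
Why: Lewis-acid ether cleavage by BBr3 removes all 20 aryl methyl ethers while diaryl ethers are inert; the product has no stereocentre.

**Compound list**
1 | 2-fluoro-3-methoxybenzaldehyde | COc1cccc(C=O)c1F | starting material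
2 | 1-(dimethoxymethyl)-2-fluoro-3-methoxybenzene | COc1cccc(C(OC)OC)c1F | intermediate
3 | 2-[3-(dimethoxymethyl)-4-fluoro-5-methoxyphenyl]-4,4,5,5-tetramethyl-1,3,2-dioxaborolane | COc1cc(B2OC(C)(C)C(C)(C)O2)cc(C(OC)OC)c1F | intermediate
4 | 3-(dimethoxymethyl)-4-fluoro-5-methoxyphenol | COc1cc(O)cc(C(OC)OC)c1F | intermediate
5 | 3,4-dichlorocyclobut-3-ene-1,2-dione (squaryl dichloride) | O=C1C(Cl)=C(Cl)C1=O | starting material
6 | 3-chloro-4-[3-(dimethoxymethyl)-4-fluoro-5-methoxyphenoxy]cyclobut-3-ene-1,2-dione | O=C1C(Cl)=C(Oc2cc(OC)c(F)c(C(OC)OC)c2)C1=O | intermediate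
7 | 3-[3-(dimethoxymethyl)-4-fluoro-5-methoxyphenoxy]-4-methoxycyclobut-3-ene-1,2-dione | COC1=C(Oc2cc(OC)c(F)c(C(OC)OC)c2)C(=O)C1=O | intermediate
8 | methyl vinyl ether (methoxyethene) | COC=C | starting material
9 | lithium 3-aryloxy-2-methoxy-1-(1-methoxyethenyl)-4-oxocyclobut-2-en-1-olate (racemic; aryl = 3-(dimethoxymethyl)-4-fluoro-5-methoxyphenyl) | [Li+].[O-]C1(C(=C)OC)C(OC)=C(Oc2cc(OC)c(F)c(C(OC)OC)c2)C1=O | intermediate
10 | 2-[3-(dimethoxymethyl)-4-fluoro-5-methoxyphenoxy]-3,4-dimethoxy-4-(1-methoxyethenyl)cyclobut-2-en-1-one (racemic) | COC(=C)C1(OC)C(OC)=C(Oc2cc(OC)c(F)c(C(OC)OC)c2)C1=O | intermediate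
11 | (3Z)-2-[3-(dimethoxymethyl)-4-fluoro-5-methoxyphenoxy]-3,4,5-trimethoxyhexa-1,3,5-trien-1-one | O=C=C(Oc1cc(OC)c(F)c(C(OC)OC)c1)/C(OC)=C(OC)\C(OC)=C | intermediate
12 | 2-[3-(dimethoxymethyl)-4-fluoro-5-methoxyphenoxy]-3,4,5-trimethoxycyclohexa-2,4-dien-1-one | O=C1CC(OC)=C(OC)C(OC)=C1Oc1cc(OC)c(F)c(C(OC)OC)c1 | intermediate
13 | 2-[3-(dimethoxymethyl)-4-fluoro-5-methoxyphenoxy]-3,4,5-trimethoxyphenol (two-ring unit) | Oc1cc(OC)c(OC)c(OC)c1Oc1cc(OC)c(F)c(C(OC)OC)c1 | intermediate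
14 | 2-fluoro-5-(2-hydroxy-4,5,6-trimethoxyphenoxy)-3-methoxybenzaldehyde | Oc1cc(OC)c(OC)c(OC)c1Oc1cc(OC)c(F)c(C=O)c1 | intermediate
15 | 5-(2-hydroxy-4,5,6-trimethoxyphenoxy)-2,3-dimethoxybenzaldehyde (capped unit, rings 9 and 10) | Oc1cc(OC)c(OC)c(OC)c1Oc1cc(OC)c(OC)c(C=O)c1 | intermediate
16 | 4-bromo-3,5-dimethoxybenzaldehyde | COc1cc(C=O)cc(OC)c1Br | starting material
17 | 4-[3-(dimethoxymethyl)-4-fluoro-5-methoxyphenoxy]-3,5-dimethoxybenzaldehyde | COc1cc(C=O)cc(OC)c1Oc1cc(OC)c(F)c(C(OC)OC)c1 | intermediate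
18 | 2-fluoro-5-(4-formyl-2,6-dimethoxyphenoxy)-3-methoxybenzaldehyde (rings 1 and 2) | COc1cc(C=O)cc(OC)c1Oc1cc(OC)c(F)c(C=O)c1 | intermediate
19 | rings 1-4 chain: ring 1 4-formyl-2,6-dimethoxyphenyl; ring 2 3-formyl-5-methoxy-1,4-phenylene; ring 3 3,4,5-trimethoxy-1,2-phenylene; ring 4 3-(dimethoxymethyl)-4-fluoro-5-methoxyphenyl | COc1cc(C=O)cc(OC)c1Oc1cc(OC)c(Oc2cc(OC)c(OC)c(OC)c2Oc2cc(OC)c(F)c(C(OC)OC)c2)c(C=O)c1 | intermediate
20 | rings 1-4 chain as 19 but ring 4 is 4-fluoro-3-formyl-5-methoxyphenyl | COc1cc(C=O)cc(OC)c1Oc1cc(OC)c(Oc2cc(OC)c(OC)c(OC)c2Oc2cc(OC)c(F)c(C=O)c2)c(C=O)c1 | intermediate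
21 | rings 1-6 chain (even rings 3-formyl-5-methoxy-1,4-phenylene; odd rings 3,4,5-trimethoxy-1,2-phenylene); ring 6 is 3-(dimethoxymethyl)-4-fluoro-5-methoxyphenyl | COc1cc(C=O)cc(OC)c1Oc1cc(OC)c(Oc2cc(OC)c(OC)c(OC)c2Oc2cc(OC)c(Oc3cc(OC)c(OC)c(OC)c3Oc3cc(OC)c(F)c(C(OC)OC)c3)c(C=O)c2)c(C=O)c1 | intermediate
22 | rings 1-6 chain as 21 but ring 6 is 4-fluoro-3-formyl-5-methoxyphenyl | COc1cc(C=O)cc(OC)c1Oc1cc(OC)c(Oc2cc(OC)c(OC)c(OC)c2Oc2cc(OC)c(Oc3cc(OC)c(OC)c(OC)c3Oc3cc(OC)c(F)c(C=O)c3)c(C=O)c2)c(C=O)c1 | intermediate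
23 | rings 1-8 chain; ring 8 is 3-(dimethoxymethyl)-4-fluoro-5-methoxyphenyl | COc1cc(C=O)cc(OC)c1Oc1cc(OC)c(Oc2cc(OC)c(OC)c(OC)c2Oc2cc(OC)c(Oc3cc(OC)c(OC)c(OC)c3Oc3cc(OC)c(Oc4cc(OC)c(OC)c(OC)c4Oc4cc(OC)c(F)c(C(OC)OC)c4)c(C=O)c3)c(C=O)c2)c(C=O)c1 | intermediate
24 | rings 1-8 chain as 23 but ring 8 is 4-fluoro-3-formyl-5-methoxyphenyl | COc1cc(C=O)cc(OC)c1Oc1cc(OC)c(Oc2cc(OC)c(OC)c(OC)c2Oc2cc(OC)c(Oc3cc(OC)c(OC)c(OC)c3Oc3cc(OC)c(Oc4cc(OC)c(OC)c(OC)c4Oc4cc(OC)c(F)c(C=O)c4)c(C=O)c3)c(C=O)c2)c(C=O)c1 | intermediate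
25 | rings 1-10 hexa-aldehyde: CHO on rings 1, 2, 4, 6, 8, 10; ring 10 is 3-formyl-4,5-dimethoxyphenyl; 20 OMe | COc1cc(C=O)cc(OC)c1Oc1cc(OC)c(Oc2cc(OC)c(OC)c(OC)c2Oc2cc(OC)c(Oc3cc(OC)c(OC)c(OC)c3Oc3cc(OC)c(Oc4cc(OC)c(OC)c(OC)c4Oc4cc(OC)c(Oc5cc(OC)c(OC)c(OC)c5Oc5cc(OC)c(OC)c(C=O)c5)c(C=O)c4)c(C=O)c3)c(C=O)c2)c(C=O)c1 | intermediate
26 | hexaformate of 27 (each CHO of 25 replaced by OCHO) | COc1cc(OC=O)cc(OC)c1Oc1cc(OC)c(Oc2cc(OC)c(OC)c(OC)c2Oc2cc(OC)c(Oc3cc(OC)c(OC)c(OC)c3Oc3cc(OC)c(Oc4cc(OC)c(OC)c(OC)c4Oc4cc(OC)c(Oc5cc(OC)c(OC)c(OC)c5Oc5cc(OC)c(OC)c(OC=O)c5)c(OC=O)c4)c(OC=O)c3)c(OC=O)c2)c(OC=O)c1 | intermediate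
27 | rings 1-10 hexaphenol (each CHO of 25 replaced by OH; 20 OMe) | COc1cc(O)cc(OC)c1Oc1cc(OC)c(Oc2cc(OC)c(OC)c(OC)c2Oc2cc(OC)c(Oc3cc(OC)c(OC)c(OC)c3Oc3cc(OC)c(Oc4cc(OC)c(OC)c(OC)c4Oc4cc(OC)c(Oc5cc(OC)c(OC)c(OC)c5Oc5cc(OC)c(OC)c(O)c5)c(O)c4)c(O)c3)c(O)c2)c(O)c1 | intermediate
28 | CNP0255890.0 (ten rings, nine diaryl ethers, 26 OH; achiral) | Oc1cc(O)c(Oc2cc(O)c(Oc3cc(O)c(O)c(O)c3Oc3cc(O)c(Oc4cc(O)c(O)c(O)c4Oc4cc(O)c(Oc5cc(O)c(O)c(O)c5Oc5cc(O)c(Oc6cc(O)c(O)c(O)c6Oc6cc(O)c(O)c(O)c6)c(O)c5)c(O)c4)c(O)c3)c(O)c2)c(O)c1 | target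

**Totals**
Total step count: 12. Longest linear sequence: 10 steps (1, 2, 3, 4, 7, 8, 9, 10, 11, 12).

**Three steps most likely to fail, with fallbacks**

Step 4 (regiochemistry of the acetyl-anion addition to the unsymmetrical squarate, or loss of aryloxide by addition–elimination). The fallback sets out from 4 and comes back at 13. Phenol 4 is coupled with purchased 2-bromo-3,4,5-trimethoxybenzaldehyde (O=Cc1cc(OC)c(OC)c(OC)c1Br) under CuI, picolinic acid and K3PO4 in DMSO at 90 °C, where the ortho-formyl group assists the Ullmann coupling. This gives 2-[3-(dimethoxymethyl)-4-fluoro-5-methoxyphenoxy]-3,4,5-trimethoxybenzaldehyde F1. Buffered mCPBA (NaHCO3, CH2Cl2) converts it into 2-[3-(dimethoxymethyl)-4-fluoro-5-methoxyphenoxy]-3,4,5-trimethoxyphenyl formate F2, and K2CO3 in MeOH releases 13. The pentaoxygenated ring is then bought rather than built.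

Step 7 (first SNAr union, diagnostic for steps 8–10: the fluoro aldehyde carries two oxygen donors and the phenoxide is ortho-substituted). The fallback sets out from 18 and comes back at 19, which the usual acid work-up turns into 20. With 2-(methylsulfonyl)ethanol and NaH in DMF the small alkoxide displaces the fluoride of 18 to give 5-(4-formyl-2,6-dimethoxyphenoxy)-3-methoxy-2-[2-(methylsulfonyl)ethoxy]benzaldehyde F3. In the same flask F3 loses methyl vinyl sulfone to give 5-(4-formyl-2,6-dimethoxyphenoxy)-2-hydroxy-3-methoxybenzaldehyde F4. Tf2O and pyridine in CH2Cl2 give 4-(4-formyl-2,6-dimethoxyphenoxy)-2-formyl-6-methoxyphenyl trifluoromethanesulfonate F5. Cross-coupling of F5 with 13 using Pd(OAc)2, tBuXPhos and K3PO4 in toluene at 100 °C forms the ether by reductive elimination instead of addition–elimination and delivers 19.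

Step 12 (twenty demethylations on an oxidation-sensitive polyphenol). The fallback sets out from 27 and comes back at 28. After BBr3 treatment and methanol quench the crude polyphenol is not purified but acetylated with Ac2O and pyridine to the hexacosa-acetate of the target F6. F6 is stable and can be purified on silica, which also removes incompletely demethylated material. Methanolysis with 1.25 M HCl in MeOH under argon then releases 28 by simple evaporation.

Further compounds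
F1 | step 4 | 2-[3-(dimethoxymethyl)-4-fluoro-5-methoxyphenoxy]-3,4,5-trimethoxybenzaldehyde | O=Cc1cc(OC)c(OC)c(OC)c1Oc1cc(OC)c(F)c(C(OC)OC)c1
F2 | step 4 | 2-[3-(dimethoxymethyl)-4-fluoro-5-methoxyphenoxy]-3,4,5-trimethoxyphenyl formate | O=COc1cc(OC)c(OC)c(OC)c1Oc1cc(OC)c(F)c(C(OC)OC)c1
F3 | step 7 | 5-(4-formyl-2,6-dimethoxyphenoxy)-3-methoxy-2-[2-(methylsulfonyl)ethoxy]benzaldehyde | COc1cc(C=O)cc(OC)c1Oc1cc(OC)c(OCCS(C)(=O)=O)c(C=O)c1
F4 | step 7 | 5-(4-formyl-2,6-dimethoxyphenoxy)-2-hydroxy-3-methoxybenzaldehyde | COc1cc(C=O)cc(OC)c1Oc1cc(OC)c(O)c(C=O)c1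
F5 | step 7 | 4-(4-formyl-2,6-dimethoxyphenoxy)-2-formyl-6-methoxyphenyl trifluoromethanesulfonate | COc1cc(C=O)cc(OC)c1Oc1cc(OC)c(OS(=O)(=O)C(F)(F)F)c(C=O)c1
F6 | step 12 | hexacosa-acetate of CNP0255890.0 (all 26 OH as OAc) | CC(=O)Oc1cc(OC(C)=O)c(Oc2cc(OC(C)=O)c(Oc3cc(OC(C)=O)c(OC(C)=O)c(OC(C)=O)c3Oc3cc(OC(C)=O)c(Oc4cc(OC(C)=O)c(OC(C)=O)c(OC(C)=O)c4Oc4cc(OC(C)=O)c(Oc5cc(OC(C)=O)c(OC(C)=O)c(OC(C)=O)c5Oc5cc(OC(C)=O)c(Oc6cc(OC(C)=O)c(OC(C)=O)c(OC(C)=O)c6Oc6cc(OC(C)=O)c(OC(C)=O)c(OC(C)=O)c6)c(OC(C)=O)c5)c(OC(C)=O)c4)c(OC(C)=O)c3)c(OC(C)=O)c2)c(OC(C)=O)c1
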